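**Strategy.** The 7-oxabicyclo[4.1.0]heptan-2-one core (C1 bears the methyl, C2 the ketone, C3 the tiglate, C4 the side chain) is read as a masked cyclohexene. The epoxide carbons C1/C6 are the alkene of a Diels–Alder adduct, the C2 ketone oxygen is the siloxy donor of a tiglic-aldehyde-derived diene, and the C3 tigloyloxy group is an acetyl activator in disguise. One catalytic enantioselective [4+2] cycloaddition of (E)-1-siloxy-2-methylbutadiene with (E)-5-bromohexa-3,5-dien-2-one forms the C2–C3 and C4–C5 ring bonds and sets C3, C4 and a temporary C2 carbinol centre. Baeyer–Villiger oxidation later excises the acetyl C–C bond; the C2 silyl ether steers epoxidation and is then oxidised away.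

Key step: step 4

Assumption: the oxazaborolidinium-catalysed cycloaddition follows the usual α-C–H···O binding model for enones, with the face chosen by the catalyst enantiomer.

Remark: bicyclic compounds are numbered as 7-oxabicyclo[4.1.0]heptanes with C1 = methyl-bearing epoxide carbon, C2 = carbinol/carbonyl carbon, C3 = acyloxy carbon, C4 = side-chain carbon, C5 = CH2, C6 = epoxide CH.

**Step 1**
Reactants: 1 (2E)-2-methylbut-2-enal (tiglic aldehyde)
Product: 2 tert-butyl(dimethyl){[(1E)-2-methylbuta-1,3-dien-1-yl]oxy}silane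
Conditions: TBSOTf, Et3N, Et2O, 0 °C → rt
Reagents that add atoms: tert-butyldimethylsilyl trifluoromethanesulfonate, CC(C)(C)[Si](C)(C)OS(=O)(=O)C(F)(F)F
Why: Soft enolisation (O-silylation of the enal, then γ-deprotonation by Et3N) should give the silyl dienol ether, the (1E) geometry following from the s-trans enal.

**Step 2**
Reactants: 3 prop-2-enal (acrolein)
Product: 5 2-bromoprop-2-enal (2-bromoacrolein), via 2,3-dibromopropanal 4 (not isolated)
Conditions: Br2, CH2Cl2, −78 → 0 °C; then Et3N, 0 °C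
Reagents that add atoms: bromine, BrBr
Why: Bromine addition to the alkene followed by amine-induced E1cB loss of HBr is the standard bromination–dehydrobromination route to an α-bromo enal.

**Step 3**
Reactants: 5 2-bromoprop-2-enal; 6 1-(triphenyl-λ5-phosphanylidene)propan-2-one
Product: 7 (3E)-5-bromohexa-3,5-dien-2-one
Conditions: CH2Cl2, 0 °C → rt
Reagents that add atoms: none
Why: Wittig olefination with a stabilised ylide is E-selective and leaves the bromoalkene untouched.

**Step 4**
Reactants: 2 tert-butyl(dimethyl){[(1E)-2-methylbuta-1,3-dien-1-yl]oxy}silane; 7 (3E)-5-bromohexa-3,5-dien-2-one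
Product: 8 1-[(1S,2S,6R)-6-(1-bromoethenyl)-2-{[tert-butyl(dimethyl)silyl]oxy}-3-methylcyclohex-3-en-1-yl]ethan-1-one
Conditions: B-(o-tolyl)oxazaborolidine from α,α-diphenylprolinol (20 mol %, of the handedness required for 8), Tf2NH (18 mol %), CH2Cl2, −78 → −40 °C
Reagents that add atoms: none
Why: The protonated oxazaborolidine binds the ketone of 7 and lowers its LUMO, so that siloxydiene 2 adds in a concerted, asynchronous normal-demand [4+2] cycloaddition; the closest known type is the oxazaborolidinium-catalysed enantioselective Diels–Alder reaction of acyclic enones with silyloxy dienes. The cyclohexene ring is closed by suprafacial [4πs+2πs] union of both diene termini with the α,β-alkene. The trans relation of acetyl (C1) and bromoethenyl (C6) follows stereospecifically from the E-alkene, the cis relation of acetyl and silyloxy (C2) from the endo transition state of the E-diene, and the absolute configuration from shielding of one enone face by the catalyst aryl groups. Regioselectivity is needed and is secured by the 1-siloxy donor, which puts the largest HOMO coefficient on the CH2 terminus (outweighing the 2-methyl group), so that this carbon bonds to the enone β-carbon and the siloxy carbon to the α-carbon. Site selectivity for the α,β-alkene over the bromoalkene is secured by the bromine, which deactivates the distal alkene and would force a quaternary C–Br centre.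

**Step 5**
Reactants: 8 1-[(1S,2S,6R)-6-(1-bromoethenyl)-2-{[tert-butyl(dimethyl)silyl]oxy}-3-methylcyclohex-3-en-1-yl]ethan-1-one
Product: 10 (1S,2S,3S,4R,6S)-4-(1-bromoethenyl)-2-{[tert-butyl(dimethyl)silyl]oxy}-1-methyl-7-oxabicyclo[4.1.0]heptan-3-yl acetate, via epoxy ketone 9 (not isolated)
Conditions: mCPBA (excess), CH2Cl2, 0 °C, then 40 °C
Reagents that add atoms: 3-chloroperbenzoic acid (mCPBA), OOC(=O)c1cccc(Cl)c1
Why: Prilezhaev epoxidation should occur anti to the allylic silyloxy group (held pseudoaxial by A(1,2) strain with the ring methyl), setting C1 and C6, and the slower Baeyer–Villiger oxidation then inserts oxygen with migration of the secondary ring carbon rather than methyl and with retention at C3; the electron-poor bromoalkene is inert to the peracid.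

**Step 6**
Reactants: 10 (1S,2S,3S,4R,6S)-4-(1-bromoethenyl)-2-{[tert-butyl(dimethyl)silyl]oxy}-1-methyl-7-oxabicyclo[4.1.0]heptan-3-yl acetate
Product: 11 (1S,2S,3S,4R,6S)-4-(1-bromoethenyl)-2-{[tert-butyl(dimethyl)silyl]oxy}-1-methyl-7-oxabicyclo[4.1.0]heptan-3-ol
Conditions: K2CO3 (cat.), MeOH, 0 °C
Reagents that add atoms: none
Why: Base-catalysed transesterification (methanolysis) removes the acetate while silyl ether, epoxide and bromoalkene survive the mild conditions.

**Step 7**
Reactants: 11 (1S,2S,3S,4R,6S)-4-(1-bromoethenyl)-2-{[tert-butyl(dimethyl)silyl]oxy}-1-methyl-7-oxabicyclo[4.1.0]heptan-3-ol; 12 (2E)-2-methylbut-2-enoyl chloride (tigloyl chloride)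
Product: 13 (1S,2S,3S,4R,6S)-4-(1-bromoethenyl)-2-{[tert-butyl(dimethyl)silyl]oxy}-1-methyl-7-oxabicyclo[4.1.0]heptan-3-yl (2E)-2-methylbut-2-enoate
Conditions: pyridine, DMAP (cat.), CH2Cl2, 0 °C → rt
Reagents that add atoms: none
Why: DMAP-catalysed acylation of the secondary alcohol; pyridine in place of a trialkylamine avoids vinylketene formation and deconjugation of the tigloyl unit.

**Step 8**
Reactants: 14 4-methylpent-3-en-1-ol
Product: 15 4-methylpent-3-enal
Conditions: Dess–Martin periodinane, CH2Cl2, 0 °C → rt; used at once as a solution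
Reagents that add atoms: none
Why: Dess–Martin oxidation under non-basic conditions should give the β,γ-unsaturated aldehyde without migration of the alkene into conjugation.

**Step 9**
Reactants: 13 (1S,2S,3S,4R,6S)-4-(1-bromoethenyl)-2-{[tert-butyl(dimethyl)silyl]oxy}-1-methyl-7-oxabicyclo[4.1.0]heptan-3-yl (2E)-2-methylbut-2-enoate; 15 4-methylpent-3-enal
Product: 16 (1S,2S,3S,4S,6S)-2-{[tert-butyl(dimethyl)silyl]oxy}-4-(3-hydroxy-6-methylhepta-1,5-dien-2-yl)-1-methyl-7-oxabicyclo[4.1.0]heptan-3-yl (2E)-2-methylbut-2-enoate (both carbinol epimers)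
Conditions: CrCl2 (excess), NiCl2 (cat.), DMF, rt
Reagents that add atoms: none
Why: Nozaki–Hiyama–Kishi coupling: nickel-catalysed activation of the C–Br bond, transmetalation to trivalent chromium and chemoselective addition of the alkenylchromium species to the aldehyde in the presence of ester, epoxide and silyl ether; the unselective carbinol centre is erased in step 11.

**Step 10**
Reactants: 16 (1S,2S,3S,4S,6S)-2-{[tert-butyl(dimethyl)silyl]oxy}-4-(3-hydroxy-6-methylhepta-1,5-dien-2-yl)-1-methyl-7-oxabicyclo[4.1.0]heptan-3-yl (2E)-2-methylbut-2-enoate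
Product: 17 (1R,2S,3S,4S,6S)-2-hydroxy-4-(3-hydroxy-6-methylhepta-1,5-dien-2-yl)-1-methyl-7-oxabicyclo[4.1.0]heptan-3-yl (2E)-2-methylbut-2-enoate (both carbinol epimers)
Conditions: HF·pyridine, pyridine, THF, 0 °C → rt
Reagents that add atoms: none
Why: Fluoride desilylation under buffered, weakly acidic conditions avoids an alkoxide and hence tigloyl migration to the cis-vicinal hydroxyl and Payne rearrangement of the epoxy alcohol.

**Step 11**
Reactants: 17 (1R,2S,3S,4S,6S)-2-hydroxy-4-(3-hydroxy-6-methylhepta-1,5-dien-2-yl)-1-methyl-7-oxabicyclo[4.1.0]heptan-3-yl (2E)-2-methylbut-2-enoate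
Product: 19 (1S,3S,4S,6S)-1-methyl-4-(6-methyl-3-oxohepta-1,5-dien-2-yl)-2-oxo-7-oxabicyclo[4.1.0]heptan-3-yl (2E)-2-methylbut-2-enoate, via hydroxy enone 18 (not isolated)
Conditions: Dess–Martin periodinane (excess), CH2Cl2, 0 °C → rt
Reagents that add atoms: none
Why: Dess–Martin oxidation should convert both secondary alcohols (the allylic one first) into the cross-conjugated enone and the epoxy ketone without base, so that C3 and the β,γ-alkene stay in place and the temporary C2 centre is erased.

**Step 12**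
Reactants: 19 (1S,3S,4S,6S)-1-methyl-4-(6-methyl-3-oxohepta-1,5-dien-2-yl)-2-oxo-7-oxabicyclo[4.1.0]heptan-3-yl (2E)-2-methylbut-2-enoate
Product: 20 (1S,3S,4S,6S)-4-[(4E)-6-hydroperoxy-6-methyl-3-oxohepta-1,4-dien-2-yl]-1-methyl-2-oxo-7-oxabicyclo[4.1.0]heptan-3-yl (2E)-2-methylbut-2-enoate
Conditions: O2, tetraphenylporphyrin (cat.), visible light, CH2Cl2, −20 °C; no reductive work-up
Reagents that add atoms: dioxygen, O=O
Why: Schenck ene reaction of singlet oxygen: only the electron-rich trisubstituted alkene reacts, and abstraction of the methylene hydrogen next to the carbonyl group (favoured in β,γ-unsaturated carbonyl compounds by developing conjugation) should give the tertiary hydroperoxide with the alkene shifted into E-conjugation.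

**Compound list**
1 | (2E)-2-methylbut-2-enal (tiglic aldehyde) | C/C=C(\C)C=O | starting material
2 | tert-butyl(dimethyl){[(1E)-2-methylbuta-1,3-dien-1-yl]oxy}silane | C=C/C(C)=C/O[Si](C)(C)C(C)(C)C | intermediate
3 | prop-2-enal (acrolein) | C=CC=O | starting material
4 | 2,3-dibromopropanal | BrCC(Br)C=O | intermediate
5 | 2-bromoprop-2-enal | C=C(Br)C=O | intermediate
6 | 1-(triphenyl-λ5-phosphanylidene)propan-2-one | CC(=O)C=P(c1ccccc1)(c1ccccc1)c1ccccc1 | starting material
7 | (3E)-5-bromohexa-3,5-dien-2-one | C=C(Br)/C=C/C(C)=O | intermediate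
8 | 1-[(1S,2S,6R)-6-(1-bromoethenyl)-2-{[tert-butyl(dimethyl)silyl]oxy}-3-methylcyclohex-3-en-1-yl]ethan-1-one | C=C(Br)[C@@H]1CC=C(C)[C@@H](O[Si](C)(C)C(C)(C)C)[C@H]1C(C)=O | intermediate
9 | 1-[(1S,2S,3S,4R,6S)-4-(1-bromoethenyl)-2-{[tert-butyl(dimethyl)silyl]oxy}-1-methyl-7-oxabicyclo[4.1.0]heptan-3-yl]ethan-1-one | C=C(Br)[C@@H]1C[C@@H]2O[C@]2(C)[C@@H](O[Si](C)(C)C(C)(C)C)[C@H]1C(C)=O | intermediate
10 | (1S,2S,3S,4R,6S)-4-(1-bromoethenyl)-2-{[tert-butyl(dimethyl)silyl]oxy}-1-methyl-7-oxabicyclo[4.1.0]heptan-3-yl acetate | C=C(Br)[C@@H]1C[C@@H]2O[C@]2(C)[C@@H](O[Si](C)(C)C(C)(C)C)[C@H]1OC(C)=O | intermediate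
11 | (1S,2S,3S,4R,6S)-4-(1-bromoethenyl)-2-{[tert-butyl(dimethyl)silyl]oxy}-1-methyl-7-oxabicyclo[4.1.0]heptan-3-ol | C=C(Br)[C@@H]1C[C@@H]2O[C@]2(C)[C@@H](O[Si](C)(C)C(C)(C)C)[C@H]1O | intermediate
12 | (2E)-2-methylbut-2-enoyl chloride (tigloyl chloride) | C/C=C(\C)C(=O)Cl | starting material
13 | (1S,2S,3S,4R,6S)-4-(1-bromoethenyl)-2-{[tert-butyl(dimethyl)silyl]oxy}-1-methyl-7-oxabicyclo[4.1.0]heptan-3-yl (2E)-2-methylbut-2-enoate | C=C(Br)[C@@H]1C[C@@H]2O[C@]2(C)[C@@H](O[Si](C)(C)C(C)(C)C)[C@H]1OC(=O)/C(C)=C/C | intermediate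
14 | 4-methylpent-3-en-1-ol | CC(C)=CCCO | starting material
15 | 4-methylpent-3-enal | CC(C)=CCC=O | intermediate
16 | (1S,2S,3S,4S,6S)-2-{[tert-butyl(dimethyl)silyl]oxy}-4-(3-hydroxy-6-methylhepta-1,5-dien-2-yl)-1-methyl-7-oxabicyclo[4.1.0]heptan-3-yl (2E)-2-methylbut-2-enoate | C=C(C(O)CC=C(C)C)[C@@H]1C[C@@H]2O[C@]2(C)[C@@H](O[Si](C)(C)C(C)(C)C)[C@H]1OC(=O)/C(C)=C/C | intermediate
17 | (1R,2S,3S,4S,6S)-2-hydroxy-4-(3-hydroxy-6-methylhepta-1,5-dien-2-yl)-1-methyl-7-oxabicyclo[4.1.0]heptan-3-yl (2E)-2-methylbut-2-enoate | C=C(C(O)CC=C(C)C)[C@@H]1C[C@@H]2O[C@]2(C)[C@@H](O)[C@H]1OC(=O)/C(C)=C/C | intermediate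
18 | (1R,2S,3S,4S,6S)-2-hydroxy-1-methyl-4-(6-methyl-3-oxohepta-1,5-dien-2-yl)-7-oxabicyclo[4.1.0]heptan-3-yl (2E)-2-methylbut-2-enoate | C=C(C(=O)CC=C(C)C)[C@@H]1C[C@@H]2O[C@]2(C)[C@@H](O)[C@H]1OC(=O)/C(C)=C/C | intermediate
19 | (1S,3S,4S,6S)-1-methyl-4-(6-methyl-3-oxohepta-1,5-dien-2-yl)-2-oxo-7-oxabicyclo[4.1.0]heptan-3-yl (2E)-2-methylbut-2-enoate | C=C(C(=O)CC=C(C)C)[C@@H]1C[C@@H]2O[C@]2(C)C(=O)[C@H]1OC(=O)/C(C)=C/C | intermediate
20 | (1S,3S,4S,6S)-4-[(4E)-6-hydroperoxy-6-methyl-3-oxohepta-1,4-dien-2-yl]-1-methyl-2-oxo-7-oxabicyclo[4.1.0]heptan-3-yl (2E)-2-methylbut-2-enoate | C=C(C(=O)/C=C/C(C)(C)OO)[C@@H]1C[C@@H]2O[C@]2(C)C(=O)[C@H]1OC(=O)/C(C)=C/C | target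

**Step count.** Total: 12 steps. Longest linear sequence: 10 steps (steps 2, 3, 4, 5, 6, 7, 9, 10, 11, 12).

**Steps most likely to fail**

Step 4. The cycloaddition may lose enantio- or site-selectivity, or the silyl dienol ether may be consumed by silyl transfer (a stepwise Mukaiyama–Michael pathway) under the strongly acidic boron catalyst. The fallback changes the activation mode from Lewis-acid binding of a ketone to iminium catalysis of an aldehyde; it sets out from 5 (with 2) and returns at 8. Aldehyde 5 is homologated with (triphenylphosphoranylidene)acetaldehyde (CH2Cl2, rt) to (2E)-4-bromopenta-2,4-dienal F1. Endo-selective cycloaddition of 2 with F1 under a 5-benzyl-2,2,3-trimethylimidazolidin-4-one hydrochloride catalyst (enantiomer chosen for the required face; MeCN with a little water, −20 °C) should give (1S,2S,6R)-6-(1-bromoethenyl)-2-{[tert-butyl(dimethyl)silyl]oxy}-3-methylcyclohex-3-ene-1-carbaldehyde F2, in which the same two ring bonds are formed. Addition of MeMgBr (THF, −78 °C) gives 1-[(1R,2S,6R)-6-(1-bromoethenyl)-2-{[tert-butyl(dimethyl)silyl]oxy}-3-methylcyclohex-3-en-1-yl]ethan-1-ol F3 (both carbinol epimers), and Dess–Martin oxidation returns 8.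

Step 5. The Baeyer–Villiger migration at the hindered ketone may stall, and during the long exposure to peracid and carboxylic acid the new epoxide may be opened. The fallback reverses the order of the two oxidations with an alkene-sparing oxidant; it sets out from 8 and returns at 10. Bis(trimethylsilyl) peroxide with catalytic Me3SiOTf (CH2Cl2, −78 → −30 °C) should perform the Baeyer–Villiger oxidation without touching the ring alkene, giving (1S,2R,6R)-6-(1-bromoethenyl)-2-{[tert-butyl(dimethyl)silyl]oxy}-3-methylcyclohex-3-en-1-yl acetate F4. Brief epoxidation with dimethyldioxirane (acetone, −20 °C), again anti to the silyloxy group, then gives 10 under neutral conditions.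

Step 12. Hydrogen abstraction from the cis methyl group may compete and divert material to the regioisomeric secondary hydroperoxide. The fallback replaces the pericyclic ene reaction by an ionic, Markovnikov-controlled sequence; it sets out from 19 and returns at 20. Bromoperoxidation of the trisubstituted alkene (1,3-dibromo-5,5-dimethylhydantoin, anhydrous H2O2 in Et2O, −40 °C) should place the hydroperoxy group on the tertiary carbon, giving (1S,3S,4S,6S)-4-(5-bromo-6-hydroperoxy-6-methyl-3-oxohept-1-en-2-yl)-1-methyl-2-oxo-7-oxabicyclo[4.1.0]heptan-3-yl (2E)-2-methylbut-2-enoate F5 (both bromide epimers). E1cB loss of HBr from this β-bromo ketone (Et3N, CH2Cl2, 0 °C) then gives 20 with the E-enone.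

**Further compounds**
F1 | step 4 | (2E)-4-bromopenta-2,4-dienal | C=C(Br)/C=C/C=O
F2 | step 4 | (1S,2S,6R)-6-(1-bromoethenyl)-2-{[tert-butyl(dimethyl)silyl]oxy}-3-methylcyclohex-3-ene-1-carbaldehyde | C=C(Br)[C@@H]1CC=C(C)[C@@H](O[Si](C)(C)C(C)(C)C)[C@H]1C=O
F3 | step 4 | 1-[(1R,2S,6R)-6-(1-bromoethenyl)-2-{[tert-butyl(dimethyl)silyl]oxy}-3-methylcyclohex-3-en-1-yl]ethan-1-ol | C=C(Br)[C@@H]1CC=C(C)[C@@H](O[Si](C)(C)C(C)(C)C)[C@H]1C(C)O
F4 | step 5 | (1S,2R,6R)-6-(1-bromoethenyl)-2-{[tert-butyl(dimethyl)silyl]oxy}-3-methylcyclohex-3-en-1-yl acetate | C=C(Br)[C@@H]1CC=C(C)[C@@H](O[Si](C)(C)C(C)(C)C)[C@H]1OC(C)=O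
F5 | step 12 | (1S,3S,4S,6S)-4-(5-bromo-6-hydroperoxy-6-methyl-3-oxohept-1-en-2-yl)-1-methyl-2-oxo-7-oxabicyclo[4.1.0]heptan-3-yl (2E)-2-methylbut-2-enoate | C=C(C(=O)CC(Br)C(C)(C)OO)[C@@H]1C[C@@H]2O[C@]2(C)C(=O)[C@H]1OC(=O)/C(C)=C/C
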